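**Retrosynthetic overview**

1. The target is reached by one hydrogenolysis (four benzyl ethers and one blocking bromine) from a benzylated bromo ketone, whose dodecanoyl group comes from bromine–lithium exchange and Weinreb acylation of a dibromo chromane.
2. The dibromo chromane is cut across ring C (the pyran ring) at O1–C2 and C3–C4: a catalytic, enantioselective oxa-[4+2] cycloaddition of an ortho-quinone methide with 4-benzyloxystyrene, the quinone methide being formed in the flask from a racemic diarylmethanol (stereoconvergent).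
3. Enabling feature: C4 is benzylic, ortho to O1 (through C4a–C8a) and para to the C7 oxygen of ring A, so C4=C4a–C8a=O1 is a latent ortho-quinone methide. C2 carries the para-oxygenated ring B, so C2=C3 is a latent electron-rich styrene of matched polarity.
4. The diarylmethanol comes from mono-lithiated tribromo-tris(benzyloxy)benzene and 4-benzyloxy-2-hydroxybenzaldehyde. The two bromines left on ring D (the phloroglucinol ring) block its nucleophilic CH positions during the key step.
5. Ring order: rings A, B and D are bought as arenes; ring C is the only ring built and is closed last, with both stereocentres.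

Key step: step 3

Assumption: the sense of induction of the chiral acid in step 3 cannot be predicted with certainty for this di-ortho-substituted quinone methide; the two enantiomers of the catalyst are equally available, and the one used is that which the first experiment shows to lead to the (2S,4S) series.

Compounds 1, 3, 7 and 10 are taken as commercially available.

**Route**

Step 1
Reactants: 1 1,3,5-tris(benzyloxy)benzene
Product: 2 1,3,5-tris(benzyloxy)-2,4,6-tribromobenzene
Conditions: NBS (3.3 equiv), MeCN, 0 °C → 40 °C, dark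
Reagents that add atoms: N-bromosuccinimide, O=C1CCC(=O)N1Br
Why: Electrophilic aromatic bromination of the three equivalent CH positions, each activated by two ortho and one para benzyloxy group, should run to the symmetrical tribromide, so that no regiochemical question arises, while exclusion of light suppresses radical bromination of the benzylic CH2 groups.

Step 2
Reactants: 2 1,3,5-tris(benzyloxy)-2,4,6-tribromobenzene; 3 4-(benzyloxy)-2-hydroxybenzaldehyde
Product: 6 rac-[4-(benzyloxy)-2-hydroxyphenyl][2,4,6-tris(benzyloxy)-3,5-dibromophenyl]methanol, via aryllithium 4 (not isolated), via sodium phenoxide 5 (not isolated)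
Conditions: 2 (1.1 equiv), n-BuLi (1.1 equiv), THF, −78 °C; then 5 [from 3 (1.0 equiv), NaH (1.05 equiv), THF, 0 °C] by cannula, −78 → 0 °C; sat. aq NH4Cl; Et3N-deactivated silica, used promptly
Reagents that add atoms: none
Why: Bromine–lithium exchange at one of three equivalent C–Br bonds followed by 1,2-addition of the aryllithium to the aldehyde of the pre-formed phenoxide (so that no aryllithium is lost to the phenol proton) should give the diarylmethanol, whose stereocentre is formed racemic on purpose because step 3 erases it.

Step 3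
Reactants: 6 rac-[4-(benzyloxy)-2-hydroxyphenyl][2,4,6-tris(benzyloxy)-3,5-dibromophenyl]methanol; 7 1-(benzyloxy)-4-ethenylbenzene (4-benzyloxystyrene)
Product: 9 (2S,4S)-7-(benzyloxy)-2-[4-(benzyloxy)phenyl]-4-[2,4,6-tris(benzyloxy)-3,5-dibromophenyl]chromane (2,4-cis), via ortho-quinone methide 8 (not isolated)
Conditions: 7 (3 equiv), 3,3'-bis(2,4,6-triisopropylphenyl)-1,1'-binaphthyl-2,2'-diyl N-triflylphosphoramide (10 mol%, as whichever enantiomer delivers the (2S,4S) chromane), PhMe, 5 Å MS, −20 °C
Reagents that add atoms: none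
Why: The chiral acid should dehydrate racemic 6 to the planar, hydrogen-bonded ortho-quinone methide 8, so that both enantiomers of 6 converge on one intermediate, which then undergoes an inverse-electron-demand oxa-Diels–Alder reaction with the electron-rich styrene 7 in which C3–C4 bond formation runs ahead of O1–C2 bond formation. The closest known reaction type is the chiral Brønsted acid catalysed [4+2] cycloaddition of ortho-quinone methides, generated from ortho-hydroxybenzhydrols, with styrenes, which gives cis-2,4-diarylchromanes. Ring C is closed by this intermolecular [4+2] cycloaddition; in its stepwise limit the styrene CH2 attacks C4 and O1 then captures the 4-benzyloxybenzyl cation at C2 in a 6-exo-trig closure. C4 is set by the catalyst, whose chiral anion stays bound to the OH of the protonated quinone methide and shields one face of the exocyclic carbon, and C2 is set relative to C4 by the endo approach of ring B to the (E)-quinone methide, which places the two aryl groups cis. The step needs regioselectivity (CH2 to C4, CHAr to O1), secured by the matched polarity of the quinone methide carbon and the styrene terminus, and chemoselectivity for the styrene over Friedel–Crafts capture by arenes and over quinone methide formation on ring D, secured by the two blocking bromines, by benzyl protection of every phenol except the one that becomes O1, and by the excess of 7.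

Step 4
Reactants: 10 dodecanoyl chloride
Product: 11 N-methoxy-N-methyldodecanamide
Conditions: MeNH(OMe)·HCl (1.1 equiv), Et3N (2.2 equiv), CH2Cl2, 0 °C → rt
Reagents that add atoms: N,O-dimethylhydroxylamine hydrochloride, CNOC.Cl
Why: N-Acylation of the hydroxylamine by the acid chloride (Weinreb amide formation) is routine and provides an acylating agent that stops at the ketone stage.

Step 5
Reactants: 9 (2S,4S)-7-(benzyloxy)-2-[4-(benzyloxy)phenyl]-4-[2,4,6-tris(benzyloxy)-3,5-dibromophenyl]chromane; 11 N-methoxy-N-methyldodecanamide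
Product: 14 1-{2,4,6-tris(benzyloxy)-3-[(2S,4S)-7-(benzyloxy)-2-[4-(benzyloxy)phenyl]chroman-4-yl]-5-bromophenyl}dodecan-1-one, via aryllithium 12 (not isolated), via lithium hemiaminal 13 (not isolated)
Conditions: n-BuLi (1.05 equiv), THF, −78 °C; then 11 (1.5 equiv), −78 → 0 °C; sat. aq NH4Cl
Reagents that add atoms: none
Why: Bromine–lithium exchange with one equivalent of n-BuLi at one of the two bromines, which are equivalent by rotation about the C4–aryl bond, followed by the Weinreb ketone synthesis through the chelated adduct 13 should install the dodecanoyl group without over-addition and without touching C2 or C4, since only the C–Br bond reacts at −78 °C.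

Step 6
Reactants: 14 1-{2,4,6-tris(benzyloxy)-3-[(2S,4S)-7-(benzyloxy)-2-[4-(benzyloxy)phenyl]chroman-4-yl]-5-bromophenyl}dodecan-1-one
Product: 15 1-{2,4,6-trihydroxy-3-[(2S,4S)-7-hydroxy-2-(4-hydroxyphenyl)chroman-4-yl]phenyl}dodecan-1-one (target)
Conditions: H2 (1 atm), 10% Pd/C, NaOAc (1.5 equiv), EtOAc–MeOH 1:1, rt
Reagents that add atoms: none
Why: Heterogeneous catalytic hydrogenolysis should cleave the four benzyl ethers and the blocking C–Br bond in one operation, with NaOAc taking up the HBr so that the acid-labile C2–O1 bond is not ionised and C2 is not epimerised, while the aryl ketone and the cyclic benzylic ether are expected to survive these mild conditions as they do in the debenzylation of flavan benzyl ethers.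

**Compound list**

1 | 1,3,5-tris(benzyloxy)benzene | c1ccc(COc2cc(OCc3ccccc3)cc(OCc3ccccc3)c2)cc1 | starting material
2 | 1,3,5-tris(benzyloxy)-2,4,6-tribromobenzene | Brc1c(OCc2ccccc2)c(Br)c(OCc2ccccc2)c(Br)c1OCc1ccccc1 | intermediate
3 | 4-(benzyloxy)-2-hydroxybenzaldehyde | O=Cc1ccc(OCc2ccccc2)cc1O | starting material
4 | [2,4,6-tris(benzyloxy)-3,5-dibromophenyl]lithium | [Li]c1c(OCc2ccccc2)c(Br)c(OCc2ccccc2)c(Br)c1OCc1ccccc1 | intermediate
5 | sodium 5-(benzyloxy)-2-formylphenolate | O=Cc1ccc(OCc2ccccc2)cc1[O-].[Na+] | intermediate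
6 | rac-[4-(benzyloxy)-2-hydroxyphenyl][2,4,6-tris(benzyloxy)-3,5-dibromophenyl]methanol (racemic) | OC(c1ccc(OCc2ccccc2)cc1O)c1c(OCc2ccccc2)c(Br)c(OCc2ccccc2)c(Br)c1OCc1ccccc1 | intermediate
7 | 1-(benzyloxy)-4-ethenylbenzene (4-benzyloxystyrene) | C=Cc1ccc(OCc2ccccc2)cc1 | starting material
8 | (E)-3-(benzyloxy)-6-[2,4,6-tris(benzyloxy)-3,5-dibromobenzylidene]cyclohexa-2,4-dien-1-one (ortho-quinone methide) | O=C1C=C(OCc2ccccc2)C=C/C1=C\c1c(OCc2ccccc2)c(Br)c(OCc2ccccc2)c(Br)c1OCc1ccccc1 | intermediate
9 | (2S,4S)-7-(benzyloxy)-2-[4-(benzyloxy)phenyl]-4-[2,4,6-tris(benzyloxy)-3,5-dibromophenyl]chromane | Brc1c(OCc2ccccc2)c(Br)c(OCc2ccccc2)c([C@H]2C[C@@H](c3ccc(OCc4ccccc4)cc3)Oc3cc(OCc4ccccc4)ccc32)c1OCc1ccccc1 | intermediate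
10 | dodecanoyl chloride | CCCCCCCCCCCC(Cl)=O | starting material
11 | N-methoxy-N-methyldodecanamide | CCCCCCCCCCCC(=O)N(C)OC | intermediate
12 | {2,4,6-tris(benzyloxy)-3-[(2S,4S)-7-(benzyloxy)-2-[4-(benzyloxy)phenyl]chroman-4-yl]-5-bromophenyl}lithium | [Li]c1c(OCc2ccccc2)c(Br)c(OCc2ccccc2)c([C@H]2C[C@@H](c3ccc(OCc4ccccc4)cc3)Oc3cc(OCc4ccccc4)ccc32)c1OCc1ccccc1 | intermediate
13 | lithium 1-{2,4,6-tris(benzyloxy)-3-[(2S,4S)-7-(benzyloxy)-2-[4-(benzyloxy)phenyl]chroman-4-yl]-5-bromophenyl}-1-[methoxy(methyl)amino]dodecan-1-olate (hemiaminal carbon not defined) | CCCCCCCCCCCC(O[Li])(N(C)OC)c1c(OCc2ccccc2)c(Br)c(OCc2ccccc2)c([C@H]2C[C@@H](c3ccc(OCc4ccccc4)cc3)Oc3cc(OCc4ccccc4)ccc32)c1OCc1ccccc1 | intermediate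
14 | 1-{2,4,6-tris(benzyloxy)-3-[(2S,4S)-7-(benzyloxy)-2-[4-(benzyloxy)phenyl]chroman-4-yl]-5-bromophenyl}dodecan-1-one | CCCCCCCCCCCC(=O)c1c(OCc2ccccc2)c(Br)c(OCc2ccccc2)c([C@H]2C[C@@H](c3ccc(OCc4ccccc4)cc3)Oc3cc(OCc4ccccc4)ccc32)c1OCc1ccccc1 | intermediate
15 | 1-{2,4,6-trihydroxy-3-[(2S,4S)-7-hydroxy-2-(4-hydroxyphenyl)chroman-4-yl]phenyl}dodecan-1-one | CCCCCCCCCCCC(=O)c1c(O)cc(O)c([C@H]2C[C@@H](c3ccc(O)cc3)Oc3cc(O)ccc32)c1O | target

**Step count**

Total steps: 6. Longest linear sequence: 5 (steps 1, 2, 3, 5, 6, from compound 1); step 4 is a one-step side branch.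

**Steps most likely to fail, with fallbacks**

Step 3. The catalyst may discriminate poorly between the faces of a quinone methide whose aryl group is di-ortho-substituted and twisted. The acid may also oligomerise the electron-rich styrene, and C2 may epimerise after the cycloaddition through reversible ionisation of the C2–O1 bond. The fallback gives up catalyst control and keeps only the substrate-controlled cis selectivity. It sets out from 6, which is treated with 7 and an achiral acid (diphenyl phosphate, 10 mol%, CH2Cl2, 0 °C) to give the racemic cis-chromane. This is a 1:1 mixture of 9 and its mirror image, (2R,4R)-7-(benzyloxy)-2-[4-(benzyloxy)phenyl]-4-[2,4,6-tris(benzyloxy)-3,5-dibromophenyl]chromane F1. The enantiomers are separated by preparative chromatography on a polysaccharide chiral stationary phase; F1 is discarded and the route is rejoined at 9.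

Step 5. The hindered, strongly basic aryllithium may take a proton from the α-CH2 of the amide, or induce loss of formaldehyde from its N-methoxy group, faster than it adds. This would return the protodebrominated arene in place of the ketone. The fallback sets out from 9 and uses the same exchange (n-BuLi, THF, −78 °C), but traps the aryllithium with dodecanal, whose addition should outrun enolisation. This gives the secondary alcohol 1-{2,4,6-tris(benzyloxy)-3-[(2S,4S)-7-(benzyloxy)-2-[4-(benzyloxy)phenyl]chroman-4-yl]-5-bromophenyl}dodecan-1-ol F2 as a mixture of carbinol epimers, which is of no consequence. Oxidation with Dess–Martin periodinane (CH2Cl2, NaHCO3, rt) then rejoins the route at 14.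

Step 6. Hydrogenolytic opening of ring C at the benzylic C2–O1 bond may compete, or debenzylation may stall at the hindered ethers next to the acyl group. The fallback avoids hydrogen altogether and sets out from 14. Radical hydrodebromination (Bu3SnH, AIBN, PhMe, 80 °C) should give 1-{2,4,6-tris(benzyloxy)-3-[(2S,4S)-7-(benzyloxy)-2-[4-(benzyloxy)phenyl]chroman-4-yl]phenyl}dodecan-1-one F3. Non-reductive debenzylation with BCl3 and pentamethylbenzene as benzyl cation scavenger (CH2Cl2, −78 °C) then arrives at 15.

**Further compounds**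

F1 | step 3 | (2R,4R)-7-(benzyloxy)-2-[4-(benzyloxy)phenyl]-4-[2,4,6-tris(benzyloxy)-3,5-dibromophenyl]chromane | Brc1c(OCc2ccccc2)c(Br)c(OCc2ccccc2)c([C@@H]2C[C@H](c3ccc(OCc4ccccc4)cc3)Oc3cc(OCc4ccccc4)ccc32)c1OCc1ccccc1
F2 | step 5 | 1-{2,4,6-tris(benzyloxy)-3-[(2S,4S)-7-(benzyloxy)-2-[4-(benzyloxy)phenyl]chroman-4-yl]-5-bromophenyl}dodecan-1-ol (carbinol epimers) | CCCCCCCCCCCC(O)c1c(OCc2ccccc2)c(Br)c(OCc2ccccc2)c([C@H]2C[C@@H](c3ccc(OCc4ccccc4)cc3)Oc3cc(OCc4ccccc4)ccc32)c1OCc1ccccc1
F3 | step 6 | 1-{2,4,6-tris(benzyloxy)-3-[(2S,4S)-7-(benzyloxy)-2-[4-(benzyloxy)phenyl]chroman-4-yl]phenyl}dodecan-1-one | CCCCCCCCCCCC(=O)c1c(OCc2ccccc2)cc(OCc2ccccc2)c([C@H]2C[C@@H](c3ccc(OCc4ccccc4)cc3)Oc3cc(OCc4ccccc4)ccc32)c1OCc1ccccc1
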